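**Plan**

1. Retrosynthetic cuts: the N–O bond (made last); the bond from pyridone C3 to the acyl carbon (3-lithiopyridine + decalin aldehyde); the bond from pyridone C5 to C1'' (5-lithiopyridine + chiral enone); in the cis-decalin the C5–C6 and C7–C8 bonds, which take out C6–C7 as a two-carbon unit; last the cyclohexene ring C1–C2–C3=C4–C4a–C8a by a Diels–Alder cut (C1–C2, C4a–C8a).
2. Forward order: the cyclohexene ring arises first (diene 3 + fumaroyl imide 7); a lactonization sorts the four side arms; the second carbocycle C4a–C5–C6–C7–C8–C8a is closed in step 12; the epoxycyclohexane ring is built on the pyridine; the fragments are joined at pyridine C3, deprotected and N-hydroxylated.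
3. Feature that makes step 12 possible: C5 and C8 are exocyclic CH2 arms held cis on the adjacent ring atoms C4a and C8a of the cyclohexene ring. A phenylsulfonyl helper on each turns them into a 1,4-dicarbanion that a 1,2-dielectrophile bridges; both helpers leave in step 13.
4. Stereochemistry: C1, C2, C4a, C8a all come from the auxiliary-controlled endo Diels–Alder reaction (step 4). C1'' comes by 1,4-induction from the CBS-derived centre C4'' of enone 25 (erased in step 21); the epoxide is set anti to the C1'' silyl ether (step 22); C4'' is re-set by hydride attack anti to the epoxide (step 23).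

Key step: step 12

Remark on locants: C1–C8a are those of the octahydronaphthalene of the target (C1 bears the acyl group, C2 the methyl group); C1''–C6'' are those of the side-chain cyclohexane (C1'' bonded to the pyridone, epoxide across C5''–C6'').
Remark on the chemistry: the facial sense of the auxiliary (step 4), of the oxazaborolidine (step 15) and of the 1,4-induction (step 19) is assigned from the usual models; if one proves reversed, the mirror-image auxiliary, catalyst or enone is used and nothing else changes.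

**Route**

Step 1
Reactants: 1 dimethyl (2E,4E)-hexa-2,4-dienedioate
Product: 2 (2E,4E)-hexa-2,4-diene-1,6-diol
Conditions: i-Bu2AlH (4.4 equiv), CH2Cl2, −78 → 0 °C; aq. potassium sodium tartrate
Reagents that add atoms: none
Why: Hydride reduction of a conjugated diester with i-Bu2AlH should stop at the bis-allylic diol and keep the E,E geometry.

Step 2
Reactants: 2 (2E,4E)-hexa-2,4-diene-1,6-diol
Product: 3 (2E,4E)-1,6-bis(tert-butyldimethylsilyloxy)hexa-2,4-diene
Conditions: TBSCl, imidazole, DMF, 0 °C → rt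
Reagents that add atoms: tert-butyldimethylsilyl chloride, CC(C)(C)[Si](C)(C)Cl
Why: Standard silylation of primary allylic alcohols gives a C2-symmetric E,E-diene, so the later cycloaddition has no regiochemical question.

Step 3
Reactants: 4 (R)-4-benzyl-1,3-oxazolidin-2-one; 5 (E)-4-tert-butoxy-4-oxobut-2-enoic acid
Product: 7 tert-butyl (E)-4-[(4R)-4-benzyl-2-oxo-1,3-oxazolidin-3-yl]-4-oxobut-2-enoate, via mixed pivalic anhydride 6 (not isolated)
Conditions: 5, t-BuCOCl, Et3N, THF, −20 °C; then 4, LiCl, −20 °C → rt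
Reagents that add atoms: none
Why: N-Acylation of an oxazolidinone through a mixed pivalic anhydride (LiCl/Et3N variant) is the standard entry to enoyl imides and should leave the tert-butyl ester alone.

Step 4
Reactants: 7 tert-butyl (E)-4-[(4R)-4-benzyl-2-oxo-1,3-oxazolidin-3-yl]-4-oxobut-2-enoate; 3 (2E,4E)-1,6-bis(tert-butyldimethylsilyloxy)hexa-2,4-diene
Product: 8 tert-butyl 6-[(4R)-4-benzyl-2-oxo-1,3-oxazolidine-3-carbonyl]-2,5-bis(tert-butyldimethylsilyloxymethyl)cyclohex-3-ene-1-carboxylate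
Conditions: Et2AlCl (1.5 equiv), CH2Cl2, −78 → −30 °C (3 in excess)
Reagents that add atoms: none
Why: In this auxiliary-controlled Diels–Alder reaction the chelated imide should react endo on the face away from the benzyl group, so the E,E-diene sets C2/C4a cis, the E-dienophile sets C1/C8a trans, the endo rule puts the C8 carbonyl cis to both CH2OTBS arms and the auxiliary sets the absolute configuration.

Step 5
Reactants: 8 tert-butyl 6-[(4R)-4-benzyl-2-oxo-1,3-oxazolidine-3-carbonyl]-2,5-bis(tert-butyldimethylsilyloxymethyl)cyclohex-3-ene-1-carboxylate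
Product: 10 tert-butyl 6-(hydroxymethyl)-1-oxo-1,3,3a,6,7,7a-hexahydro-2-benzofuran-7-carboxylate, via diol imide 9 (not isolated)
Conditions: HF·pyridine, THF–pyridine, 0 °C → rt; then Et3N, DMAP (cat.), CH2Cl2, rt
Reagents that add atoms: none
Why: After desilylation only the C5 hydroxyl is cis and adjacent to the activated N-acyl imide, so intramolecular acyl transfer (5-exo-trig lactonization) should close the cis-fused γ-lactone, release the auxiliary and tell the two CH2OH arms apart.

Step 6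
Reactants: 10 tert-butyl 6-(hydroxymethyl)-1-oxo-1,3,3a,6,7,7a-hexahydro-2-benzofuran-7-carboxylate
Product: 11 tert-butyl 6-(iodomethyl)-1-oxo-1,3,3a,6,7,7a-hexahydro-2-benzofuran-7-carboxylate
Conditions: I2, PPh3, imidazole, CH2Cl2, 0 °C → rt
Reagents that add atoms: iodine, II
Why: The Appel reaction converts the remaining primary alcohol into the iodide under neutral conditions that spare lactone, ester and alkene.

Step 7
Reactants: 11 tert-butyl 6-(iodomethyl)-1-oxo-1,3,3a,6,7,7a-hexahydro-2-benzofuran-7-carboxylate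
Product: 12 tert-butyl 6-methyl-1-oxo-1,3,3a,6,7,7a-hexahydro-2-benzofuran-7-carboxylate
Conditions: Bu3SnH (2 equiv, 0.5 M), AIBN (cat.), toluene, 80 °C
Reagents that add atoms: none
Why: Radical dehalogenation turns CH2I into the C2 methyl group, and the high tin hydride concentration should trap the primary radical before homoallyl–cyclopropylcarbinyl rearrangement.

Step 8
Reactants: 12 tert-butyl 6-methyl-1-oxo-1,3,3a,6,7,7a-hexahydro-2-benzofuran-7-carboxylate
Product: 13 tert-butyl 5,6-bis(hydroxymethyl)-2-methylcyclohex-3-ene-1-carboxylate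
Conditions: LiBH4, THF, 0 °C
Reagents that add atoms: none
Why: LiBH4 should reduce the γ-lactone to the cis-1,4-diol much faster than the hindered tert-butyl ester, which keeps C1 at the carboxyl level and distinct from C5 and C8.

Step 9
Reactants: 13 tert-butyl 5,6-bis(hydroxymethyl)-2-methylcyclohex-3-ene-1-carboxylate
Product: 14 tert-butyl 5,6-bis(methanesulfonyloxymethyl)-2-methylcyclohex-3-ene-1-carboxylate
Conditions: MsCl (2.5 equiv), Et3N, CH2Cl2, −10 °C
Reagents that add atoms: methanesulfonyl chloride, CS(=O)(=O)Cl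
Why: Fast sulfene-type mesylation at low temperature should convert both primary alcohols before a mono-mesylate can close to a tetrahydrofuran.

Step 10
Reactants: 14 tert-butyl 5,6-bis(methanesulfonyloxymethyl)-2-methylcyclohex-3-ene-1-carboxylate
Product: 15 tert-butyl 2-methyl-5,6-bis(phenylsulfonylmethyl)cyclohex-3-ene-1-carboxylate
Conditions: PhSO2Na (3 equiv), n-Bu4NI (cat.), DMF, 50 °C
Reagents that add atoms: sodium benzenesulfinate, [Na+].[O-]S(=O)c1ccccc1
Why: SN2 S-alkylation of the sulfinate installs the two phenylsulfonyl helper groups that acidify C5 and C8.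

Step 11
Reactants: 15 tert-butyl 2-methyl-5,6-bis(phenylsulfonylmethyl)cyclohex-3-ene-1-carboxylate
Product: 16 [2-methyl-5,6-bis(phenylsulfonylmethyl)cyclohex-3-en-1-yl]methanol
Conditions: LiAlH4, THF, 0 °C
Reagents that add atoms: none
Why: LiAlH4 reduces the ester to the primary alcohol while sulfones and the isolated alkene are inert at 0 °C, which removes the acidic C1–H and the electrophilic ester before the carbanion step.

Step 12
Reactants: 16 [2-methyl-5,6-bis(phenylsulfonylmethyl)cyclohex-3-en-1-yl]methanol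
Product: 19 [2-methyl-5,8-bis(phenylsulfonyl)-1,2,4a,5,6,7,8,8a-octahydronaphthalen-1-yl]methanol, via trilithio species 17 (not isolated), via monoalkylated carbanion 18 (not isolated)
Conditions: n-BuLi (3.1 equiv), THF–DMPU, −78 °C; then TsOCH2CH2OTs (1.05 equiv), slow addition, −78 → 0 °C; aq. NH4Cl
Reagents that add atoms: ethane-1,2-diyl bis(4-methylbenzenesulfonate), Cc1ccc(cc1)S(=O)(=O)OCCOS(=O)(=O)c1ccc(C)cc1
Why: Three equivalents of base give the lithium alkoxide and the two α-sulfonyl carbanions at C5 and C8; one carbanion displaces a tosylate of the reagent in an intermolecular SN2 step (first of the C5–C6 and C7–C8 bonds), and the tethered 2-tosyloxyethyl arm is then displaced by the other carbanion (second bond). The closest known reaction type is the cycloalkylation of α,α'-dilithiated bis-sulfones (and of malonate-type dianions) with 1,2-dielectrophiles. The new ring C4a–C5–C6–C7–C8–C8a closes in the 6-exo-tet mode. No lasting stereocentre is formed: C5 and C8 arise as epimer mixtures that vanish in step 13, while C1, C2, C4a and C8a are not acidic and are carried unchanged from step 4. The step needs C- over O-alkylation, which the far lower nucleophilicity of a lithium alkoxide should secure, and ring closure over oligomerization, which the cis placement of the two arms on C4a/C8a and slow addition should secure. A sulfonate and not a bromide electrophile is used to avoid halogen transfer to the carbanions.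

Step 13
Reactants: 19 [2-methyl-5,8-bis(phenylsulfonyl)-1,2,4a,5,6,7,8,8a-octahydronaphthalen-1-yl]methanol
Product: 20 [(1R,2S,4aR,8aR)-2-methyl-1,2,4a,5,6,7,8,8a-octahydronaphthalen-1-yl]methanol
Conditions: Na(Hg) (6%), Na2HPO4, MeOH–THF, −20 °C → rt
Reagents that add atoms: none
Why: Buffered reductive desulfonylation by electron transfer should cleave both secondary C–SO2Ph bonds to CH2 and leave the C3=C4 alkene and all stereocentres untouched.

Step 14
Reactants: 20 [(1R,2S,4aR,8aR)-2-methyl-1,2,4a,5,6,7,8,8a-octahydronaphthalen-1-yl]methanol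
Product: 21 (1R,2S,4aR,8aR)-2-methyl-1,2,4a,5,6,7,8,8a-octahydronaphthalene-1-carbaldehyde
Conditions: Dess–Martin periodinane, NaHCO3, CH2Cl2, 0 °C → rt
Reagents that add atoms: none
Why: Buffered Dess–Martin oxidation gives the α-branched aldehyde, whose C1 substituent is already trans to both neighbours (the thermodynamically preferred arrangement).

Step 15
Reactants: 22 1,4-dioxaspiro[4.5]dec-6-en-8-one
Product: 23 (S)-1,4-dioxaspiro[4.5]dec-6-en-8-ol
Conditions: (R)-2-methyl-CBS-oxazaborolidine (10 mol%), BH3·SMe2, THF, −20 °C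
Reagents that add atoms: none
Why: Corey–Bakshi–Shibata reduction of the cyclic enone (alkenyl arm as the large group) should set the carbinol centre by catalyst control with 1,2-selectivity.

Step 16
Reactants: 23 (S)-1,4-dioxaspiro[4.5]dec-6-en-8-ol
Product: 24 (S)-8-(4-methoxybenzyloxy)-1,4-dioxaspiro[4.5]dec-6-ene
Conditions: NaH, 4-MeOC6H4CH2Cl, n-Bu4NI (cat.), THF–DMF, 0 °C → rt
Reagents that add atoms: 4-methoxybenzyl chloride, COc1ccc(CCl)cc1
Why: Williamson etherification gives a PMB ether that is orthogonal to the silyl ethers used later.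

Step 17
Reactants: 24 (S)-8-(4-methoxybenzyloxy)-1,4-dioxaspiro[4.5]dec-6-ene
Product: 25 (S)-4-(4-methoxybenzyloxy)cyclohex-2-en-1-one
Conditions: 1 M HCl, THF, rt
Reagents that add atoms: water, O
Why: Mild acid hydrolysis of the dioxolane unmasks the enone without touching the stereocentre.

Step 18
Reactants: 26 5-bromo-2,4-dichloropyridine
Product: 27 5-bromo-2,4-bis[2-(trimethylsilyl)ethoxy]pyridine
Conditions: Me3SiCH2CH2OH (2.5 equiv), NaH, DMF, 0 → 80 °C
Reagents that add atoms: 2-(trimethylsilyl)ethanol, C[Si](C)(C)CCO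
Why: Double SNAr at the activated 4- and 2-positions installs fluoride-labile ethers of the future 4-hydroxy-2-pyridone, while the unactivated 5-bromide survives.

Step 19
Reactants: 27 5-bromo-2,4-bis[2-(trimethylsilyl)ethoxy]pyridine; 25 (S)-4-(4-methoxybenzyloxy)cyclohex-2-en-1-one
Product: 30 5-[4-(4-methoxybenzyloxy)-1-(triethylsilyloxy)cyclohex-2-en-1-yl]-2,4-bis[2-(trimethylsilyl)ethoxy]pyridine, via 5-lithiopyridine 28 (not isolated), via lithium alkoxide 29 (not isolated)
Conditions: n-BuLi, THF, −78 °C; then 25, −78 °C; then TESOTf, 2,6-lutidine, −78 → 0 °C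
Reagents that add atoms: triethylsilyl trifluoromethanesulfonate, CC[Si](CC)(CC)OS(=O)(=O)C(F)(F)F
Why: Bromine–lithium exchange and 1,2-addition of the aryllithium to the enone, expected on the face anti to the C4'' alkoxy group (1,4-induction), set C1'' with its oxygen cis to the PMB ether, and the tertiary alkoxide is silylated in the same flask.

Step 20
Reactants: 30 5-[4-(4-methoxybenzyloxy)-1-(triethylsilyloxy)cyclohex-2-en-1-yl]-2,4-bis[2-(trimethylsilyl)ethoxy]pyridine
Product: 31 4-{4,6-bis[2-(trimethylsilyl)ethoxy]pyridin-3-yl}-4-(triethylsilyloxy)cyclohex-2-en-1-ol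
Conditions: DDQ, CH2Cl2–pH 7 buffer, 0 °C
Reagents that add atoms: none
Why: Oxidative PMB cleavage under buffered conditions frees the secondary allylic alcohol without touching the tertiary silyl ether or the trimethylsilylethyl ethers.

Step 21
Reactants: 31 4-{4,6-bis[2-(trimethylsilyl)ethoxy]pyridin-3-yl}-4-(triethylsilyloxy)cyclohex-2-en-1-ol
Product: 32 4-{4,6-bis[2-(trimethylsilyl)ethoxy]pyridin-3-yl}-4-(triethylsilyloxy)cyclohex-2-en-1-one
Conditions: Dess–Martin periodinane, NaHCO3, CH2Cl2, 0 °C → rt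
Reagents that add atoms: none
Why: Dess–Martin oxidation gives the γ-silyloxy enone and deliberately erases C4'', whose only task was to relay chirality to C1''.

Step 22
Reactants: 32 4-{4,6-bis[2-(trimethylsilyl)ethoxy]pyridin-3-yl}-4-(triethylsilyloxy)cyclohex-2-en-1-one
Product: 33 4-{4,6-bis[2-(trimethylsilyl)ethoxy]pyridin-3-yl}-2,3-epoxy-4-(triethylsilyloxy)cyclohexan-1-one
Conditions: t-BuOOH (in decane), DBU, CH2Cl2, 0 °C → rt
Reagents that add atoms: tert-butyl hydroperoxide, CC(C)(C)OO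
Why: In this Weitz–Scheffer-type nucleophilic epoxidation the peroxide should add to the β-carbon anti to the pseudoaxial triethylsilyloxy group on C1'', placing the epoxide trans to O1'' and cis to the pyridyl group, while the pyridine nitrogen is not oxidized.

Step 23
Reactants: 33 4-{4,6-bis[2-(trimethylsilyl)ethoxy]pyridin-3-yl}-2,3-epoxy-4-(triethylsilyloxy)cyclohexan-1-one
Product: 34 4-{4,6-bis[2-(trimethylsilyl)ethoxy]pyridin-3-yl}-2,3-epoxy-4-(triethylsilyloxy)cyclohexan-1-ol
Conditions: NaBH4, CeCl3·7H2O, MeOH, −78 °C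
Reagents that add atoms: none
Why: In this Luche reduction hydride should attack the ketone anti to the adjacent epoxide oxygen, giving the C4'' alcohol cis to the epoxide.

Step 24
Reactants: 34 4-{4,6-bis[2-(trimethylsilyl)ethoxy]pyridin-3-yl}-2,3-epoxy-4-(triethylsilyloxy)cyclohexan-1-ol
Product: 35 5-[2,3-epoxy-1,4-bis(triethylsilyloxy)cyclohexyl]-2,4-bis[2-(trimethylsilyl)ethoxy]pyridine
Conditions: TESCl, imidazole, DMF, 0 °C → rt
Reagents that add atoms: triethylsilyl chloride, CC[Si](CC)(CC)Cl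
Why: Silylation of the secondary alcohol leaves no acidic O–H for the metalation and no second oxidizable carbinol for step 26.

Step 25
Reactants: 35 5-[2,3-epoxy-1,4-bis(triethylsilyloxy)cyclohexyl]-2,4-bis[2-(trimethylsilyl)ethoxy]pyridine; 21 (1R,2S,4aR,8aR)-2-methyl-1,2,4a,5,6,7,8,8a-octahydronaphthalene-1-carbaldehyde
Product: 37 secondary carbinol joining decalin C1 to pyridine C3, via 3-lithiopyridine 36 (not isolated)
Conditions: n-BuLi, THF, −78 → −30 °C; then 21, −78 °C; aq. NH4Cl
Reagents that add atoms: none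
Why: Directed ortho-metalation occurs at C3, flanked by the two alkoxy groups, and the aryllithium adds to the α-branched aldehyde; the carbinol configuration is of no consequence.

Step 26
Reactants: 37 secondary carbinol joining decalin C1 to pyridine C3
Product: 38 fully protected 3-acylpyridine
Conditions: Dess–Martin periodinane, NaHCO3, CH2Cl2, rt
Reagents that add atoms: none
Why: Dess–Martin oxidation converts the hindered carbinol into the aryl ketone while alkene, epoxide and silyl ethers are inert.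

Step 27
Reactants: 38 fully protected 3-acylpyridine
Product: 39 N-deoxyfischerin (1H-pyridin-2-one)
Conditions: TBAF (6 equiv), AcOH, THF, 0 °C → rt
Reagents that add atoms: none
Why: Buffered fluoride should cleave both triethylsilyl ethers and both 2-(trimethylsilyl)ethyl ethers (β-elimination of ethene, eased by the 3-acyl group), unveiling the 3-acyl-4-hydroxy-2-pyridone with the epoxide intact.

Step 28
Reactants: 39 N-deoxyfischerin (1H-pyridin-2-one)
Product: 41 fischerin, via persilylated pyridine 40 (not isolated)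
Conditions: (Me3Si)2NH, Me3SiCl (cat.), reflux, then evaporation; MoO(O2)2·pyridine·HMPA, CH2Cl2, rt; aq. tetrasodium EDTA, then dilute citric acid
Reagents that add atoms: oxodiperoxo(pyridine)(hexamethylphosphoric triamide)molybdenum, O=[Mo]12(OO1)OO2.c1ccncc1.CN(C)P(=O)(N(C)C)N(C)C
Why: N-Hydroxylation of a 2-pyridone through its O-silyl imidate with a molybdenum peroxo complex is a known route to 1-hydroxy-2-pyridones, and the hindered cis-disubstituted C3=C4 alkene should react far more slowly with this reagent than the ring nitrogen.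

**Compound list**

1 | dimethyl (2E,4E)-hexa-2,4-dienedioate | COC(=O)/C=C/C=C/C(=O)OC | starting material
2 | (2E,4E)-hexa-2,4-diene-1,6-diol | OC/C=C/C=C/CO | intermediate
3 | (2E,4E)-1,6-bis(tert-butyldimethylsilyloxy)hexa-2,4-diene | CC(C)(C)[Si](C)(C)OC/C=C/C=C/CO[Si](C)(C)C(C)(C)C | intermediate
4 | (R)-4-benzyl-1,3-oxazolidin-2-one | O=C1N[C@H](Cc2ccccc2)CO1 | starting material
5 | (E)-4-tert-butoxy-4-oxobut-2-enoic acid (mono-tert-butyl fumarate) | CC(C)(C)OC(=O)/C=C/C(=O)O | starting material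
6 | mixed anhydride of 5 with pivalic acid (not isolated) | CC(C)(C)OC(=O)/C=C/C(=O)OC(=O)C(C)(C)C | intermediate
7 | tert-butyl (E)-4-[(4R)-4-benzyl-2-oxo-1,3-oxazolidin-3-yl]-4-oxobut-2-enoate | CC(C)(C)OC(=O)/C=C/C(=O)N1C(=O)OC[C@H]1Cc1ccccc1 | intermediate
8 | tert-butyl 6-[(4R)-4-benzyl-2-oxo-1,3-oxazolidine-3-carbonyl]-2,5-bis(tert-butyldimethylsilyloxymethyl)cyclohex-3-ene-1-carboxylate; ring atoms 1, 2, 5, 6 are target C1, C2, C4a, C8a; the 2-, 5- and 6-substituents cis, the 1-ester trans to them | CC(C)(C)[Si](C)(C)OC[C@H]1C=C[C@@H](CO[Si](C)(C)C(C)(C)C)[C@@H](C(=O)N2C(=O)OC[C@H]2Cc2ccccc2)[C@@H]1C(=O)OC(C)(C)C | intermediate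
9 | diol imide, 8 without the two silyl groups (not isolated) | OC[C@H]1C=C[C@@H](CO)[C@@H](C(=O)N2C(=O)OC[C@H]2Cc2ccccc2)[C@@H]1C(=O)OC(C)(C)C | intermediate
10 | tert-butyl 6-(hydroxymethyl)-1-oxo-1,3,3a,6,7,7a-hexahydro-2-benzofuran-7-carboxylate; cis-fused lactone C5–O–C8(=O), CH2OH cis to the lactone CH2, ester trans to both neighbours | OC[C@H]1C=C[C@H]2COC(=O)[C@H]2[C@@H]1C(=O)OC(C)(C)C | intermediate
11 | tert-butyl 6-(iodomethyl)-1-oxo-1,3,3a,6,7,7a-hexahydro-2-benzofuran-7-carboxylate, configuration as 10 | IC[C@H]1C=C[C@H]2COC(=O)[C@H]2[C@@H]1C(=O)OC(C)(C)C | intermediate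
12 | tert-butyl 6-methyl-1-oxo-1,3,3a,6,7,7a-hexahydro-2-benzofuran-7-carboxylate, configuration as 10 | C[C@H]1C=C[C@H]2COC(=O)[C@H]2[C@@H]1C(=O)OC(C)(C)C | intermediate
13 | tert-butyl 5,6-bis(hydroxymethyl)-2-methylcyclohex-3-ene-1-carboxylate; 2-methyl, 5- and 6-CH2OH cis, ester trans | C[C@H]1C=C[C@@H](CO)[C@@H](CO)[C@@H]1C(=O)OC(C)(C)C | intermediate
14 | tert-butyl 5,6-bis(methanesulfonyloxymethyl)-2-methylcyclohex-3-ene-1-carboxylate, configuration as 13 | C[C@H]1C=C[C@@H](COS(C)(=O)=O)[C@@H](COS(C)(=O)=O)[C@@H]1C(=O)OC(C)(C)C | intermediate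
15 | tert-butyl 2-methyl-5,6-bis(phenylsulfonylmethyl)cyclohex-3-ene-1-carboxylate, configuration as 13 | C[C@H]1C=C[C@@H](CS(=O)(=O)c2ccccc2)[C@@H](CS(=O)(=O)c2ccccc2)[C@@H]1C(=O)OC(C)(C)C | intermediate
16 | [2-methyl-5,6-bis(phenylsulfonylmethyl)cyclohex-3-en-1-yl]methanol, configuration as 13 | C[C@H]1C=C[C@@H](CS(=O)(=O)c2ccccc2)[C@@H](CS(=O)(=O)c2ccccc2)[C@@H]1CO | intermediate
17 | trilithio derivative of 16: lithium alkoxide, both α-sulfonyl carbons lithiated (not isolated) | [Li+].[Li+].[Li+].C[C@H]1C=C[C@@H]([CH-]S(=O)(=O)c2ccccc2)[C@@H]([CH-]S(=O)(=O)c2ccccc2)[C@@H]1C[O-] | intermediate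
18 | monoalkylated carbanion: C5 carries CH2CH2OTs, C8 still lithiated (not isolated) | [Li+].[Li+].C[C@H]1C=C[C@@H](C(CCOS(=O)(=O)c2ccc(C)cc2)S(=O)(=O)c2ccccc2)[C@@H]([CH-]S(=O)(=O)c2ccccc2)[C@@H]1C[O-] | intermediate
19 | [2-methyl-5,8-bis(phenylsulfonyl)-1,2,4a,5,6,7,8,8a-octahydronaphthalen-1-yl]methanol; cis-fused, C1, C2, C4a, C8a as in 20, epimer mixture at C5 and C8 | C[C@H]1C=C[C@H]2C(S(=O)(=O)c3ccccc3)CCC(S(=O)(=O)c3ccccc3)[C@H]2[C@@H]1CO | intermediate
20 | [(1R,2S,4aR,8aR)-2-methyl-1,2,4a,5,6,7,8,8a-octahydronaphthalen-1-yl]methanol | C[C@H]1C=C[C@H]2CCCC[C@H]2[C@@H]1CO | intermediate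
21 | (1R,2S,4aR,8aR)-2-methyl-1,2,4a,5,6,7,8,8a-octahydronaphthalene-1-carbaldehyde | C[C@H]1C=C[C@H]2CCCC[C@H]2[C@@H]1C=O | intermediate
22 | 1,4-dioxaspiro[4.5]dec-6-en-8-one | O=C1C=CC2(CC1)OCCO2 | starting material
23 | (S)-1,4-dioxaspiro[4.5]dec-6-en-8-ol | O[C@@H]1C=CC2(CC1)OCCO2 | intermediate
24 | (S)-8-(4-methoxybenzyloxy)-1,4-dioxaspiro[4.5]dec-6-ene | COc1ccc(CO[C@@H]2C=CC3(CC2)OCCO3)cc1 | intermediate
25 | (S)-4-(4-methoxybenzyloxy)cyclohex-2-en-1-one | COc1ccc(CO[C@@H]2C=CC(=O)CC2)cc1 | intermediate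
26 | 5-bromo-2,4-dichloropyridine | Clc1cc(Cl)c(Br)cn1 | starting material
27 | 5-bromo-2,4-bis[2-(trimethylsilyl)ethoxy]pyridine | C[Si](C)(C)CCOc1cc(OCC[Si](C)(C)C)c(Br)cn1 | intermediate
28 | 5-lithio-2,4-bis[2-(trimethylsilyl)ethoxy]pyridine (not isolated) | [Li]c1cnc(OCC[Si](C)(C)C)cc1OCC[Si](C)(C)C | intermediate
29 | lithium alkoxide of the 1,2-adduct, O1'' cis to the PMB ether (not isolated) | C[Si](C)(C)CCOc1cc(OCC[Si](C)(C)C)c(cn1)[C@@]1(O[Li])CC[C@H](OCc2ccc(OC)cc2)C=C1 | intermediate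
30 | 5-[4-(4-methoxybenzyloxy)-1-(triethylsilyloxy)cyclohex-2-en-1-yl]-2,4-bis[2-(trimethylsilyl)ethoxy]pyridine; silyloxy and PMB-oxy groups cis | C[Si](C)(C)CCOc1cc(OCC[Si](C)(C)C)c(cn1)[C@@]1(O[Si](CC)(CC)CC)CC[C@H](OCc2ccc(OC)cc2)C=C1 | intermediate
31 | 4-{4,6-bis[2-(trimethylsilyl)ethoxy]pyridin-3-yl}-4-(triethylsilyloxy)cyclohex-2-en-1-ol; OH cis to the silyloxy group | C[Si](C)(C)CCOc1cc(OCC[Si](C)(C)C)c(cn1)[C@@]1(O[Si](CC)(CC)CC)CC[C@H](O)C=C1 | intermediate
32 | 4-{4,6-bis[2-(trimethylsilyl)ethoxy]pyridin-3-yl}-4-(triethylsilyloxy)cyclohex-2-en-1-one | C[Si](C)(C)CCOc1cc(OCC[Si](C)(C)C)c(cn1)[C@@]1(O[Si](CC)(CC)CC)CCC(=O)C=C1 | intermediate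
33 | 4-{4,6-bis[2-(trimethylsilyl)ethoxy]pyridin-3-yl}-2,3-epoxy-4-(triethylsilyloxy)cyclohexan-1-one; epoxide trans to the silyloxy group, cis to the pyridyl group | C[Si](C)(C)CCOc1cc(OCC[Si](C)(C)C)c(cn1)[C@@]1(O[Si](CC)(CC)CC)CCC(=O)[C@H]2O[C@H]21 | intermediate
34 | 4-{4,6-bis[2-(trimethylsilyl)ethoxy]pyridin-3-yl}-2,3-epoxy-4-(triethylsilyloxy)cyclohexan-1-ol; OH cis to the epoxide | C[Si](C)(C)CCOc1cc(OCC[Si](C)(C)C)c(cn1)[C@@]1(O[Si](CC)(CC)CC)CC[C@@H](O)[C@H]2O[C@H]21 | intermediate
35 | 5-[2,3-epoxy-1,4-bis(triethylsilyloxy)cyclohexyl]-2,4-bis[2-(trimethylsilyl)ethoxy]pyridine, configuration as 34 | C[Si](C)(C)CCOc1cc(OCC[Si](C)(C)C)c(cn1)[C@@]1(O[Si](CC)(CC)CC)CC[C@@H](O[Si](CC)(CC)CC)[C@H]2O[C@H]21 | intermediate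
36 | 3-lithio derivative of 35 (not isolated) | [Li]c1c(OCC[Si](C)(C)C)c([C@@]2(O[Si](CC)(CC)CC)CC[C@@H](O[Si](CC)(CC)CC)[C@H]3O[C@H]32)cnc1OCC[Si](C)(C)C | intermediate
37 | secondary carbinol from 21 and 36: decalin C1–CH(OH)–pyridine C3, epimer mixture at the carbinol carbon | C[C@H]1C=C[C@H]2CCCC[C@H]2[C@@H]1C(O)c1c(OCC[Si](C)(C)C)c([C@@]2(O[Si](CC)(CC)CC)CC[C@@H](O[Si](CC)(CC)CC)[C@H]3O[C@H]32)cnc1OCC[Si](C)(C)C | intermediate
38 | fully protected 3-acylpyridine (ketone of 37) | C[C@H]1C=C[C@H]2CCCC[C@H]2[C@@H]1C(=O)c1c(OCC[Si](C)(C)C)c([C@@]2(O[Si](CC)(CC)CC)CC[C@@H](O[Si](CC)(CC)CC)[C@H]3O[C@H]32)cnc1OCC[Si](C)(C)C | intermediate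
39 | N-deoxyfischerin: the 4-hydroxy-1H-pyridin-2-one lacking the N-hydroxyl | C[C@H]1C=C[C@H]2CCCC[C@H]2[C@@H]1C(=O)c1c(O)c([C@@]2(O)CC[C@@H](O)[C@H]3O[C@H]32)c[nH]c1=O | intermediate
40 | tetrakis(trimethylsilyl) derivative of 39: 2,4-bis(trimethylsilyloxy)pyridine with both side-chain alcohols silylated (not isolated) | C[C@H]1C=C[C@H]2CCCC[C@H]2[C@@H]1C(=O)c1c(O[Si](C)(C)C)c([C@@]2(O[Si](C)(C)C)CC[C@@H](O[Si](C)(C)C)[C@H]3O[C@H]32)cnc1O[Si](C)(C)C | intermediate
41 | fischerin: 5-[(1R,2S,5R,6R)-2,5-dihydroxy-7-oxabicyclo[4.1.0]heptan-2-yl]-1,4-dihydroxy-3-{[(1R,2S,4aR,8aR)-2-methyl-1,2,4a,5,6,7,8,8a-octahydronaphthalen-1-yl]carbonyl}pyridin-2(1H)-one | C[C@H]1C=C[C@H]2CCCC[C@H]2[C@@H]1C(=O)c1c(O)c([C@@]2(O)CC[C@@H](O)[C@H]3O[C@H]32)cn(O)c1=O | target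

**Totals and risks**

Total step count: 28. Longest linear sequence: 17 steps (steps 1, 2, 4–14, 25–28).

Steps most likely to fail:

1. Step 12. The trilithiated species may form incompletely or aggregate, and intermolecular double alkylation (oligomers) or alkylation on the alkoxide oxygen may compete with the 6-exo ring closure. Fallback: from dimesylate 14, two copper-catalysed couplings with vinylmagnesium bromide (Li2CuCl4 cat., THF, −30 → 0 °C) would give the cis-diallyl ester F1. Ring-closing metathesis with the second-generation Grubbs catalyst (CH2Cl2, 40 °C) would close the second ring as the hexahydronaphthalene ester F2. Hydrogenation with RhCl(PPh3)3 (H2, benzene) should saturate the unhindered C6=C7 alkene in preference to C3=C4, which is flanked by the C2 and C4a stereocentres, to give the octahydronaphthalene ester F3. LiAlH4 reduction of F3 returns to alcohol 20.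

2. Step 19. The 1,4-induction by the remote PMB ether may be weak, so that the aryllithium adds to both faces of the enone and C1'' is formed as an epimer mixture. Fallback: from bromide 27, the same bromine–lithium exchange followed by addition to 4,4-dimethoxycyclohexa-2,5-dien-1-one would give the achiral dienol ketal F4. Mild aqueous acid would give the p-quinol F5, and TESOTf/2,6-lutidine its silyl ether F6. A copper hydride-catalysed enantioselective conjugate reduction (Cu(OAc)2, (R)-DTBM-SEGPHOS or its enantiomer, polymethylhydrosiloxane, t-BuOH, toluene) of one of the two enantiotopic enone arms would then set C1'' by catalyst control and return to enone 32.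

3. Step 28. Oxygen transfer may be slow or may go in part to the C3=C4 alkene, and the polar product may be lost on work-up. Fallback: the N–O bond is made before the alkene-bearing fragment is attached. From 35, directed metalation (n-BuLi, THF, −78 °C) and quenching with iodine would give the 3-iodopyridine F7. mCPBA (CH2Cl2, rt) would give the pyridine N-oxide F8. Iodine–magnesium exchange (i-PrMgCl·LiCl, THF, −40 °C) and addition to aldehyde 21 would give the carbinol N-oxide F9, and Dess–Martin oxidation the ketone N-oxide F10. Buffered TBAF would then cleave all silyl groups; loss of the 2-(trimethylsilyl)ethyl group from the 2-alkoxypyridine N-oxide gives the 1-hydroxy-2-pyridone directly, returning to the route at 41.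

**Further compounds**

F1 | step 12 | tert-butyl 2-methyl-5,6-bis(prop-2-en-1-yl)cyclohex-3-ene-1-carboxylate, configuration as 13 | C[C@H]1C=C[C@@H](CC=C)[C@@H](CC=C)[C@@H]1C(=O)OC(C)(C)C
F2 | step 12 | tert-butyl cis-fused 2-methyl-1,2,4a,5,8,8a-hexahydronaphthalene-1-carboxylate, configuration as 20 | C[C@H]1C=C[C@H]2CC=CC[C@H]2[C@@H]1C(=O)OC(C)(C)C
F3 | step 12 | tert-butyl 2-methyl-1,2,4a,5,6,7,8,8a-octahydronaphthalene-1-carboxylate, configuration as 20 | C[C@H]1C=C[C@H]2CCCC[C@H]2[C@@H]1C(=O)OC(C)(C)C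
F4 | step 19 | 1-{4,6-bis[2-(trimethylsilyl)ethoxy]pyridin-3-yl}-4,4-dimethoxycyclohexa-2,5-dien-1-ol | COC1(OC)C=CC(O)(c2cnc(OCC[Si](C)(C)C)cc2OCC[Si](C)(C)C)C=C1
F5 | step 19 | 4-{4,6-bis[2-(trimethylsilyl)ethoxy]pyridin-3-yl}-4-hydroxycyclohexa-2,5-dien-1-one | O=C1C=CC(O)(c2cnc(OCC[Si](C)(C)C)cc2OCC[Si](C)(C)C)C=C1
F6 | step 19 | 4-{4,6-bis[2-(trimethylsilyl)ethoxy]pyridin-3-yl}-4-(triethylsilyloxy)cyclohexa-2,5-dien-1-one | O=C1C=CC(O[Si](CC)(CC)CC)(c2cnc(OCC[Si](C)(C)C)cc2OCC[Si](C)(C)C)C=C1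
F7 | step 28 | 3-iodo derivative of 35 | Ic1c(OCC[Si](C)(C)C)c([C@@]2(O[Si](CC)(CC)CC)CC[C@@H](O[Si](CC)(CC)CC)[C@H]3O[C@H]32)cnc1OCC[Si](C)(C)C
F8 | step 28 | N-oxide of the 3-iodopyridine | Ic1c(OCC[Si](C)(C)C)c([C@@]2(O[Si](CC)(CC)CC)CC[C@@H](O[Si](CC)(CC)CC)[C@H]3O[C@H]32)c[n+]([O-])c1OCC[Si](C)(C)C
F9 | step 28 | N-oxide of carbinol 37, epimer mixture at the carbinol carbon | C[C@H]1C=C[C@H]2CCCC[C@H]2[C@@H]1C(O)c1c(OCC[Si](C)(C)C)c([C@@]2(O[Si](CC)(CC)CC)CC[C@@H](O[Si](CC)(CC)CC)[C@H]3O[C@H]32)c[n+]([O-])c1OCC[Si](C)(C)C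
F10 | step 28 | N-oxide of ketone 38 | C[C@H]1C=C[C@H]2CCCC[C@H]2[C@@H]1C(=O)c1c(OCC[Si](C)(C)C)c([C@@]2(O[Si](CC)(CC)CC)CC[C@@H](O[Si](CC)(CC)CC)[C@H]3O[C@H]32)c[n+]([O-])c1OCC[Si](C)(C)C
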